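**Retrosynthetic overview**

1. Feature: ring A of the flavanone carries four contiguous substituents (the C4 acyl carbon on C4a, O1 on C8a, prenyl on C8, OH on C7). A polarised 1-methoxy-3-silyloxy diene adding across the C4a=C8a bond of a preformed ring C sets all four at once, so ring A is built last.
2. Glabrol ⇒ its 4'-MOM ether ⇒ [4+2] cycloaddition (bonds C4a–C5 and C8–C8a) with loss of methanol and benzenesulfinic acid ⇒ (S)-2-aryl-5-(phenylsulfonyl)-2,3-dihydro-4H-pyran-4-one + (1E,3Z)-1-methoxy-7-methyl-3-(trimethylsilyloxy)octa-1,3,6-triene.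
3. Sulfonyl pyranone ⇒ 5-iodo pyranone ⇒ (S)-2-aryl-2,3-dihydro-4H-pyran-4-one ⇒ catalytic asymmetric hetero-Diels–Alder reaction (sets C2) of 4-(methoxymethoxy)-3-prenylbenzaldehyde, made from 4-hydroxybenzaldehyde and prenyl bromide.
4. Triene ⇒ silylation and α′-prenylation of (E)-4-methoxybut-3-en-2-one.
5. Ring order: ring B (purchased) → ring C (step 3) → ring A (step 8).

Key step: step 8

Remark on numbering: flavanone locants (O1, C2, C3, C4, C4a, C5–C8, C8a) are used for the pyranone precursors too; pyranone C5 is C4a and pyranone C6 is C8a.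

Assumption: the (S)-BINOL/Ti(OiPr)4 catalyst is taken to direct the silyloxy diene to the Si face of the aryl aldehyde, as it does in the related allylation and aldol additions, which gives the (S)-pyranone; if the sense proves opposite on this aldehyde, (R)-BINOL is used instead.

**Route**

Step 1
Reactants: 1 4-hydroxybenzaldehyde; 2 prenyl bromide (1-bromo-3-methylbut-2-ene)
Product: 3 4-hydroxy-3-(3-methylbut-2-en-1-yl)benzaldehyde
Conditions: 10% aq. KOH, rt, 24 h
Reagents that add atoms: none
Why: Phenoxide C-alkylation: in water the oxygen of the ambident phenoxide is strongly solvated, so SN2 attack of the ortho carbon (para is blocked by the formyl group) on the primary allylic bromide should give the linear ortho-prenyl phenol, which is separated from O-prenyl ether and bis-alkylated material by chromatography.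

Step 2
Reactants: 3 4-hydroxy-3-(3-methylbut-2-en-1-yl)benzaldehyde
Product: 4 4-(methoxymethoxy)-3-(3-methylbut-2-en-1-yl)benzaldehyde
Conditions: MOMCl, K2CO3, acetone, 0 °C to rt
Reagents that add atoms: chloromethyl methyl ether, COCCl
Why: Williamson-type O-alkylation of the phenoxide by the reactive α-chloro ether; the MOM acetal keeps the phenol from cyclising onto the prenyl group and from reacting with iodine or base later.

Step 3
Reactants: 4 4-(methoxymethoxy)-3-(3-methylbut-2-en-1-yl)benzaldehyde; 5 (E)-1-methoxy-3-(trimethylsilyloxy)buta-1,3-diene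
Product: 7 (S)-2-[4-(methoxymethoxy)-3-(3-methylbut-2-en-1-yl)phenyl]-2,3-dihydro-4H-pyran-4-one, via silylated aldol adduct 6 (not isolated)
Conditions: Ti(OiPr)4 (10 mol%), (S)-BINOL (20 mol%), 4 Å MS, Et2O, −20 °C; then TFA, CH2Cl2, 0 °C, brief
Reagents that add atoms: none
Why: Catalytic asymmetric hetero-Diels–Alder reaction in its Mukaiyama aldol–cyclisation form: the BINOL–titanium Lewis acid activates the aldehyde and exposes its Si face to the diene terminus, which sets C2 as (S) by catalyst control, and TFA then closes ring C by 6-endo oxa-Michael addition with loss of methanol.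

Step 4
Reactants: 7 (S)-2-[4-(methoxymethoxy)-3-(3-methylbut-2-en-1-yl)phenyl]-2,3-dihydro-4H-pyran-4-one
Product: 8 (S)-5-iodo-2-[4-(methoxymethoxy)-3-(3-methylbut-2-en-1-yl)phenyl]-2,3-dihydro-4H-pyran-4-one
Conditions: I2, pyridine, CH2Cl2, 0 °C to rt
Reagents that add atoms: iodine, II
Why: Electrophilic α-iodination of an enone with iodine and pyridine: C4a is the nucleophilic α-carbon of the vinylogous ester and the oxocarbenium intermediate loses its proton to pyridine, while the MOM ether, the prenyl alkene (no internal nucleophile to trap an iodonium ion) and C2 should be untouched.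

Step 5
Reactants: 8 (S)-5-iodo-2-[4-(methoxymethoxy)-3-(3-methylbut-2-en-1-yl)phenyl]-2,3-dihydro-4H-pyran-4-one; 9 sodium benzenesulfinate
Product: 10 (S)-2-[4-(methoxymethoxy)-3-(3-methylbut-2-en-1-yl)phenyl]-5-(phenylsulfonyl)-2,3-dihydro-4H-pyran-4-one
Conditions: CuI (20 mol%), 1,10-phenanthroline (20 mol%), DMSO, 80 °C, argon
Reagents that add atoms: none
Why: Ullmann-type copper-catalysed C–S coupling of a vinyl iodide with a sulfinate salt, helped by the neighbouring carbonyl oxygen as a ligand for copper; the medium is essentially neutral, so C2 is not exposed to enolisation and ring opening.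

Step 6
Reactants: 11 (E)-4-methoxybut-3-en-2-one; 2 prenyl bromide
Product: 12 (E)-1-methoxy-7-methylocta-1,6-dien-3-one
Conditions: LiN(SiMe3)2, THF, −78 °C; then 2, DMPU, −78 to −20 °C
Reagents that add atoms: none
Why: Kinetic α′-alkylation of a vinylogous ester (Stork–Danheiser type): the hindered amide base removes a methyl proton at −78 °C without conjugate addition, and the lithium enolate is alkylated by the allylic bromide at its primary carbon.

Step 7
Reactants: 12 (E)-1-methoxy-7-methylocta-1,6-dien-3-one
Product: 13 (1E,3Z)-1-methoxy-7-methyl-3-(trimethylsilyloxy)octa-1,3,6-triene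
Conditions: TMSOTf, Et3N, Et2O, 0 °C; filtration under argon, used without chromatography
Reagents that add atoms: trimethylsilyl trifluoromethanesulfonate, C[Si](C)(C)OS(=O)(=O)C(F)(F)F
Why: Soft enolisation with silyl triflate and amine should give the silyl dienol ether with the preferred 3Z geometry (silyloxy and CH2 cis), which places the prenyl-bearing chain on the outside of the s-cis diene as the cycloaddition requires.

Step 8
Reactants: 10 (S)-2-[4-(methoxymethoxy)-3-(3-methylbut-2-en-1-yl)phenyl]-5-(phenylsulfonyl)-2,3-dihydro-4H-pyran-4-one; 13 (1E,3Z)-1-methoxy-7-methyl-3-(trimethylsilyloxy)octa-1,3,6-triene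
Product: 16 (S)-glabrol 4'-methoxymethyl ether, via cycloadduct 14 (not isolated), via sulfonyl enone 15 (not isolated)
Conditions: 13 (2.5 equiv), toluene, 90 °C; then 0.5 M HCl, THF, 0 °C; then DBU, CH2Cl2, 0 °C to rt
Reagents that add atoms: none
Why: The C4a=C8a bond of 10 carries both the C4 carbonyl and the sulfonyl group on C4a and is electrophilic at C8a, so it should take up the electron-rich diene 13 in a concerted, asynchronous normal-demand Diels–Alder reaction in which the nucleophilic diene terminus C4 (bearing the prenyl CH2) bonds to C8a and the methoxy-bearing C1 to C4a, closing ring A by intermolecular [4+2] cycloaddition with the silyloxy carbon as C7. The closest known reaction type is the benzannulation of 1-methoxy-3-silyloxy dienes with alkenes that carry a carbonyl group and a sulfonyl or sulfinyl leaving group, and with chromones bearing an acceptor at C3. Dilute acid then hydrolyses the silyl enol ether and eliminates methanol to give the 4a-sulfonyl-5-en-7-one 15, and DBU enolises C7 towards C8 and removes H-8a from the resulting cyclohexa-1,3-dienol with loss of benzenesulfinate, a syn 1,2-elimination (H-8a and the sulfonyl group are cis after suprafacial addition) that is driven by aromatisation and leaves the 7-OH free. The stereocentres formed in 14 at C4a, C5, C8 and C8a are all erased, so endo/exo and facial selectivity do not matter, and C2 is kept because no step breaks the C2–O1 bond and the base contact is short and cold. The selectivity that the step needs is regiochemical (prenyl at C8, oxygen at C7) together with periselectivity for the carbon diene over oxadiene or Michael pathways; the first is secured by the match between the largest HOMO coefficient of the diene at C4 and the β-carbon C8a of the doubly activated enone, the second by running the addition thermally without Lewis acid.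

Step 9
Reactants: 16 (S)-glabrol 4'-methoxymethyl ether
Product: 17 (S)-glabrol
Conditions: 3 M aq. HCl, MeOH, rt to 40 °C
Reagents that add atoms: none
Why: Acid-catalysed acetal cleavage: protonation of the MOM ether releases the phenol and a methoxymethyl cation that methanol captures, and the dilute acid and mild temperature should spare the two ortho-prenyl phenols from cyclisation to chromans and leave C2 configurationally intact.

**Compound list**

1 | 4-hydroxybenzaldehyde | O=Cc1ccc(O)cc1 | starting material
2 | prenyl bromide (1-bromo-3-methylbut-2-ene) | CC(C)=CCBr | starting material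
3 | 4-hydroxy-3-(3-methylbut-2-en-1-yl)benzaldehyde | CC(C)=CCc1cc(C=O)ccc1O | intermediate
4 | 4-(methoxymethoxy)-3-(3-methylbut-2-en-1-yl)benzaldehyde | CC(C)=CCc1cc(C=O)ccc1OCOC | intermediate
5 | (E)-1-methoxy-3-(trimethylsilyloxy)buta-1,3-diene | CO/C=C/C(=C)O[Si](C)(C)C | starting material
6 | (S,E)-1-methoxy-5-[4-(methoxymethoxy)-3-(3-methylbut-2-en-1-yl)phenyl]-5-(trimethylsilyloxy)pent-1-en-3-one | CC(C)=CCc1cc([C@@H](O[Si](C)(C)C)CC(=O)/C=C/OC)ccc1OCOC | intermediate (not isolated)
7 | (S)-2-[4-(methoxymethoxy)-3-(3-methylbut-2-en-1-yl)phenyl]-2,3-dihydro-4H-pyran-4-one | CC(C)=CCc1cc([C@@H]2CC(=O)C=CO2)ccc1OCOC | intermediate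
8 | (S)-5-iodo-2-[4-(methoxymethoxy)-3-(3-methylbut-2-en-1-yl)phenyl]-2,3-dihydro-4H-pyran-4-one | CC(C)=CCc1cc([C@@H]2CC(=O)C(I)=CO2)ccc1OCOC | intermediate
9 | sodium benzenesulfinate | O=S([O-])c1ccccc1.[Na+] | starting material
10 | (S)-2-[4-(methoxymethoxy)-3-(3-methylbut-2-en-1-yl)phenyl]-5-(phenylsulfonyl)-2,3-dihydro-4H-pyran-4-one | CC(C)=CCc1cc([C@@H]2CC(=O)C(S(=O)(=O)c3ccccc3)=CO2)ccc1OCOC | intermediate
11 | (E)-4-methoxybut-3-en-2-one | CO/C=C/C(C)=O | starting material
12 | (E)-1-methoxy-7-methylocta-1,6-dien-3-one | CO/C=C/C(=O)CCC=C(C)C | intermediate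
13 | (1E,3Z)-1-methoxy-7-methyl-3-(trimethylsilyloxy)octa-1,3,6-triene | CO/C=C/C(O[Si](C)(C)C)=C/CC=C(C)C | intermediate
14 | (2S)-5-methoxy-2-[4-(methoxymethoxy)-3-(3-methylbut-2-en-1-yl)phenyl]-8-(3-methylbut-2-en-1-yl)-4a-(phenylsulfonyl)-7-(trimethylsilyloxy)-2,3,4a,5,8,8a-hexahydro-4H-chromen-4-one (cis-fused, mixture of diastereomers at the new centres) | CC(C)=CCc1cc([C@@H]2CC(=O)C3(S(=O)(=O)c4ccccc4)C(OC)C=C(O[Si](C)(C)C)C(CC=C(C)C)C3O2)ccc1OCOC | intermediate (not isolated)
15 | (2S)-2-[4-(methoxymethoxy)-3-(3-methylbut-2-en-1-yl)phenyl]-8-(3-methylbut-2-en-1-yl)-4a-(phenylsulfonyl)-2,3,8,8a-tetrahydro-4H-chromene-4,7(4aH)-dione (cis-fused, mixture of diastereomers) | CC(C)=CCc1cc([C@@H]2CC(=O)C3(S(=O)(=O)c4ccccc4)C=CC(=O)C(CC=C(C)C)C3O2)ccc1OCOC | intermediate (not isolated)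
16 | (S)-glabrol 4'-methoxymethyl ether, (S)-7-hydroxy-2-[4-(methoxymethoxy)-3-(3-methylbut-2-en-1-yl)phenyl]-8-(3-methylbut-2-en-1-yl)chroman-4-one | CC(C)=CCc1cc([C@@H]2CC(=O)c3ccc(O)c(CC=C(C)C)c3O2)ccc1OCOC | intermediate
17 | (S)-glabrol, (S)-7-hydroxy-2-[4-hydroxy-3-(3-methylbut-2-en-1-yl)phenyl]-8-(3-methylbut-2-en-1-yl)chroman-4-one | CC(C)=CCc1cc([C@@H]2CC(=O)c3ccc(O)c(CC=C(C)C)c3O2)ccc1O | target

**Step count**

Total: 9 steps. Longest linear sequence: 7 steps (1 → 3 → 4 → 7 → 8 → 10 → 16 → 17).

**Steps most likely to fail, with fallbacks**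

1. Step 8 (key step). The cycloaddition may be slow relative to decomposition of the diene, or the acceptor may react as an oxadiene or by Michael addition and ring opening. Above all, the syn elimination of benzenesulfinate from 15 may stall or be outrun by β-elimination of O1 from the C7 enolate, which would open ring C and allow re-closure at C5. The fallback changes the leaving group to a sulfoxide, whose thermal syn elimination uses exactly the cis H-8a and needs no base. It sets out from iodide 8 and returns to the route at 16. Coupling of 8 with thiophenol (Pd2(dba)3, Xantphos, iPr2NEt, dioxane, 80 °C) should give (S)-2-[4-(methoxymethoxy)-3-(3-methylbut-2-en-1-yl)phenyl]-5-(phenylsulfanyl)-2,3-dihydro-4H-pyran-4-one F1. Hydrogen peroxide in hexafluoroisopropanol should oxidise sulfur selectively, without epoxidising the prenyl group, to the 5-(phenylsulfinyl) pyranone F2; both sulfur epimers serve. F2 and diene 13 are combined with Eu(fod)3 at rt (chelation of the sulfinyl and carbonyl oxygens) to give the sulfinyl cycloadduct F3. Dilute acid at 0 °C removes the silyl group and methanol to give the sulfinyl enone F4, in which H-8a is the only syn β-hydrogen. Warming F4 in toluene at 50–60 °C should expel benzenesulfenic acid and give 16 directly.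

2. Step 5. The push–pull vinyl iodide may suffer conjugate addition of sulfinate with opening of ring C, protodeiodination, or slow erosion of C2 by enolisation and ring opening in hot DMSO. The fallback builds the sulfone in before ring C is closed and avoids cross-coupling on the pyranone. It sets out from aldehyde 4 and returns at 10. Mukaiyama aldol addition of 1-(tert-butylthio)-1-(trimethylsilyloxy)ethene to 4 with the same (S)-BINOL/Ti(OiPr)4 catalyst (same facial sense as step 3) gives S-tert-butyl (S)-3-[4-(methoxymethoxy)-3-(3-methylbut-2-en-1-yl)phenyl]-3-(trimethylsilyloxy)propanethioate F5, which is desilylated on acidic work-up to the β-hydroxy thioester F6. Lithiated methyl phenyl sulfone (3 equiv, THF, −78 °C) acylates at the thioester to give (S)-4-hydroxy-4-aryl-1-(phenylsulfonyl)butan-2-one F7. Condensation with N,N-dimethylformamide dimethyl acetal at the active methylene gives the sulfonyl enaminone F8, and with PPTS its hydroxyl displaces dimethylamine to close ring C as 10.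

3. Step 1. The ambident phenoxide may give mainly O-prenyl ether and over-alkylated products, leaving little of 3. The fallback makes the aryl–prenyl bond by cross-coupling. It sets out from 1 and returns at 4. Bromination of 1 (Br2, CHCl3, 0 °C) gives 3-bromo-4-hydroxybenzaldehyde F9, protection (MOMCl, K2CO3, acetone) gives 3-bromo-4-(methoxymethoxy)benzaldehyde F10, and Stille coupling with tributyl(3-methylbut-2-en-1-yl)stannane (Pd(PPh3)4, DMF, 90 °C) should deliver 4 with the linear prenyl group.

**Further compounds**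

F1 | step 8 | (S)-2-[4-(methoxymethoxy)-3-(3-methylbut-2-en-1-yl)phenyl]-5-(phenylsulfanyl)-2,3-dihydro-4H-pyran-4-one | CC(C)=CCc1cc([C@@H]2CC(=O)C(Sc3ccccc3)=CO2)ccc1OCOC
F2 | step 8 | (2S)-2-[4-(methoxymethoxy)-3-(3-methylbut-2-en-1-yl)phenyl]-5-(phenylsulfinyl)-2,3-dihydro-4H-pyran-4-one (both sulfur epimers) | CC(C)=CCc1cc([C@@H]2CC(=O)C(S(=O)c3ccccc3)=CO2)ccc1OCOC
F3 | step 8 | (2S)-5-methoxy-2-[4-(methoxymethoxy)-3-(3-methylbut-2-en-1-yl)phenyl]-8-(3-methylbut-2-en-1-yl)-4a-(phenylsulfinyl)-7-(trimethylsilyloxy)-2,3,4a,5,8,8a-hexahydro-4H-chromen-4-one | CC(C)=CCc1cc([C@@H]2CC(=O)C3(S(=O)c4ccccc4)C(OC)C=C(O[Si](C)(C)C)C(CC=C(C)C)C3O2)ccc1OCOC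
F4 | step 8 | (2S)-2-[4-(methoxymethoxy)-3-(3-methylbut-2-en-1-yl)phenyl]-8-(3-methylbut-2-en-1-yl)-4a-(phenylsulfinyl)-2,3,8,8a-tetrahydro-4H-chromene-4,7(4aH)-dione | CC(C)=CCc1cc([C@@H]2CC(=O)C3(S(=O)c4ccccc4)C=CC(=O)C(CC=C(C)C)C3O2)ccc1OCOC
F5 | step 5 | S-tert-butyl (S)-3-[4-(methoxymethoxy)-3-(3-methylbut-2-en-1-yl)phenyl]-3-(trimethylsilyloxy)propanethioate | CC(C)=CCc1cc([C@@H](O[Si](C)(C)C)CC(=O)SC(C)(C)C)ccc1OCOC
F6 | step 5 | S-tert-butyl (S)-3-hydroxy-3-[4-(methoxymethoxy)-3-(3-methylbut-2-en-1-yl)phenyl]propanethioate | CC(C)=CCc1cc([C@@H](O)CC(=O)SC(C)(C)C)ccc1OCOC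
F7 | step 5 | (S)-4-hydroxy-4-[4-(methoxymethoxy)-3-(3-methylbut-2-en-1-yl)phenyl]-1-(phenylsulfonyl)butan-2-one | CC(C)=CCc1cc([C@@H](O)CC(=O)CS(=O)(=O)c2ccccc2)ccc1OCOC
F8 | step 5 | (S)-1-(dimethylamino)-5-hydroxy-5-[4-(methoxymethoxy)-3-(3-methylbut-2-en-1-yl)phenyl]-2-(phenylsulfonyl)pent-1-en-3-one | CC(C)=CCc1cc([C@@H](O)CC(=O)C(=CN(C)C)S(=O)(=O)c2ccccc2)ccc1OCOC
F9 | step 1 | 3-bromo-4-hydroxybenzaldehyde | O=Cc1ccc(O)c(Br)c1
F10 | step 1 | 3-bromo-4-(methoxymethoxy)benzaldehyde | COCOc1ccc(C=O)cc1Br
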